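**Plan**

- Retrosynthesis cuts the stilbene C=C bond first (benzodioxane aldehyde plus benzylic phosphonate). It then cuts, in one operation, the C2–aryl bond and the C3–O4 bond of the 1,4-benzodioxane. Last it cuts the O1–C2 bond of the resulting (Z)-β-aryloxystyrene, giving a phenol and an arylacetylene, both from 3,4-dihydroxybenzaldehyde.
- Forward, the open-chain enol ether is assembled first. The dioxane ring, the only ring made, closes when an aryl triflate is added across the enol ether. The styryl arm is joined afterwards and five acetals are removed at the end.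
- Enabling feature: the catechol ring on C3 has a free hydroxyl para to C3, so a C3–palladium bond can leave as a p-quinone methide, onto which the ring A hydroxyl (O4, para to the formyl carbon) closes. C2, bound to O1 (meta to that carbon), is the oxygen-bearing carbon of an aryl enol ether and is therefore the site that takes up the aryl group.
- Stereochemistry: C2 (S) comes from enantioface-selective insertion under a chiral bisphosphine on palladium. C3 (S) comes from reversible, trans-selective closure on the quinone methide. The E stilbene comes from the phosphonate olefination.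

Key step: step 8

Remark on numbering: in the benzodioxane, O1 is the ring oxygen meta to the formyl (later styryl) carbon of ring A, C2 carries the resorcinol ring, C3 the catechol ring, O4 is para to that carbon, and the carbon itself is C7; with this numbering the target is (2S,3S), trans.

Assumption: (R)-BINAP is taken to direct the aryl group to the enantioface of the enol ether that leads to (2S); if the sense of induction proves opposite, (S)-BINAP is used and nothing else changes.

**Route**

Step 1
Reactants: 1 3,4-dihydroxybenzaldehyde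
Product: 2 4-(allyloxy)-3-hydroxybenzaldehyde
Conditions: allyl bromide (1.05 equiv), NaHCO3, NaI (cat.), DMF, 40 °C
Reagents that add atoms: allyl bromide, C=CCBr
Why: Williamson etherification under weak-base control, in which the 4-hydroxyl (para to the formyl group, the more acidic phenol) is ionised preferentially by NaHCO3 and alkylated, leaving the 3-hydroxyl free.

Step 2
Reactants: 2 4-(allyloxy)-3-hydroxybenzaldehyde
Product: 3 4-(allyloxy)-3-(methoxymethoxy)benzaldehyde
Conditions: MOMCl, iPr2NEt, CH2Cl2, 0 °C to rt
Reagents that add atoms: chloromethyl methyl ether, COCCl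
Why: Williamson-type O-alkylation of the remaining phenol gives an acetal that is stable to the basic steps ahead and orthogonal to the allyl ethers.

Step 3
Reactants: 3 4-(allyloxy)-3-(methoxymethoxy)benzaldehyde
Product: 4 1-(allyloxy)-4-ethynyl-2-(methoxymethoxy)benzene
Conditions: dimethyl (1-diazo-2-oxopropyl)phosphonate, K2CO3, MeOH, rt
Reagents that add atoms: dimethyl (1-diazo-2-oxopropyl)phosphonate, CC(=O)C(=[N+]=[N-])P(=O)(OC)OC
Why: Seyferth–Gilbert homologation in the Ohira–Bestmann variant converts the non-enolisable, electron-rich aryl aldehyde into the terminal alkyne under mild carbonate conditions that leave allyl and methoxymethyl ethers untouched.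

Step 4
Reactants: 2 4-(allyloxy)-3-hydroxybenzaldehyde + 4 1-(allyloxy)-4-ethynyl-2-(methoxymethoxy)benzene
Product: 5 4-(allyloxy)-3-({(Z)-2-[4-(allyloxy)-3-(methoxymethoxy)phenyl]ethenyl}oxy)benzaldehyde
Conditions: Cs2CO3 (30 mol %), DMSO, 95 °C, argon
Reagents that add atoms: none
Why: Base-catalysed anti-Markovnikov hydrophenoxylation of an arylacetylene, in which the caesium phenoxide of 2 adds to the terminal alkyne carbon and the benzylic vinyl anion is protonated anti to the incoming oxygen, should give the kinetic Z enol ether if the reaction is stopped before Z to E drift.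

Step 5
Reactants: 5 4-(allyloxy)-3-({(Z)-2-[4-(allyloxy)-3-(methoxymethoxy)phenyl]ethenyl}oxy)benzaldehyde
Product: 6 4-hydroxy-3-({(Z)-2-[4-hydroxy-3-(methoxymethoxy)phenyl]ethenyl}oxy)benzaldehyde
Conditions: Pd(PPh3)4 (5 mol %), morpholine (6 equiv), THF, rt
Reagents that add atoms: none
Why: Tsuji–Trost deallylation, in which zerovalent palladium ionises each aryl allyl ether to a π-allylpalladium phenoxide and morpholine captures the allyl group, should leave the aldehyde, the acetal and the Z enol ether untouched.

Step 6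
Reactants: 7 phloroglucinol
Product: 8 3,5-bis(methoxymethoxy)phenol
Conditions: MOMCl (2.0 equiv), iPr2NEt (2.2 equiv), DMF, 0 °C to rt; chromatography
Reagents that add atoms: chloromethyl methyl ether, COCCl
Why: Statistical Williamson-type O-alkylation of the threefold symmetric triol with two equivalents of the chloride should give the bis-ether, separable by chromatography from mono- and tris-ether.

Step 7
Reactants: 8 3,5-bis(methoxymethoxy)phenol
Product: 9 3,5-bis(methoxymethoxy)phenyl trifluoromethanesulfonate
Conditions: PhNTf2, Et3N, DMAP (cat.), CH2Cl2, 0 °C to rt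
Reagents that add atoms: N-phenylbis(trifluoromethanesulfonimide), O=S(=O)(N(c1ccccc1)S(=O)(=O)C(F)(F)F)C(F)(F)F
Why: O-Sulfonylation of the phenol with a mild triflyl donor gives the aryl triflate without acid that could harm the acetals.

Step 8
Reactants: 6 4-hydroxy-3-({(Z)-2-[4-hydroxy-3-(methoxymethoxy)phenyl]ethenyl}oxy)benzaldehyde + 9 3,5-bis(methoxymethoxy)phenyl trifluoromethanesulfonate
Product: 11 (2S,3S)-2-[3,5-bis(methoxymethoxy)phenyl]-3-[4-hydroxy-3-(methoxymethoxy)phenyl]-2,3-dihydro-1,4-benzodioxine-7-carbaldehyde, via p-quinone methide 10 (not isolated)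
Conditions: Pd2(dba)3 (2.5 mol %), (R)-BINAP (6 mol %), 1,2,2,6,6-pentamethylpiperidine (2.5 equiv), 1,4-dioxane, 70 °C, argon
Reagents that add atoms: none
Why: Proposed new method: zerovalent palladium carrying (R)-BINAP should insert into the aryl–OTf bond of 9, and the cationic arylpalladium species should bind the Z enol ether of 6 and deliver its aryl group to C2, leaving palladium on benzylic C3; loss of the para phenolic proton of the catechol ring then releases zerovalent palladium and p-quinone methide 10, which the ring A hydroxyl closes. The closest known reaction types are the enantioselective Heck arylation of cyclic enol ethers with aryl triflates under palladium–BINAP catalysis and the palladium-catalysed difunctionalisation of hydroxystyrenes that runs through quinone methides, but their union on an acyclic β-aryloxystyrene is without precedent. The dioxane ring closes by 6-exo-trig oxa-Michael addition of O4 (the hydroxyl para to the formyl group) to the methide carbon C3. C2 is fixed in the migratory insertion, in which the chiral bisphosphine selects the enantioface of the alkene, and C3 is fixed in the ring closure, which is reversible under the basic conditions and should settle on the trans (diequatorial) diaryl arrangement, any cis isomer reopening to 10. The step needs aryl transfer to C2 and not to C3, secured by the enol ether oxygen on C2 together with benzylic stabilisation of palladium at C3 and by a hindered amine base that leaves both phenols un-ionised until after insertion. It also needs quinone methide release to outrun β-hydride elimination toward C2, which the free para hydroxyl secures by offering a heterolytic exit that requires neither a vacant coordination site nor rotation about the C2–C3 bond.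

Step 9
Reactants: 11 (2S,3S)-2-[3,5-bis(methoxymethoxy)phenyl]-3-[4-hydroxy-3-(methoxymethoxy)phenyl]-2,3-dihydro-1,4-benzodioxine-7-carbaldehyde
Product: 12 (2S,3S)-2-[3,5-bis(methoxymethoxy)phenyl]-3-[3,4-bis(methoxymethoxy)phenyl]-2,3-dihydro-1,4-benzodioxine-7-carbaldehyde
Conditions: MOMCl, iPr2NEt, CH2Cl2, 0 °C to rt
Reagents that add atoms: chloromethyl methyl ether, COCCl
Why: Williamson-type O-alkylation caps the one remaining phenol, so that the C3–O4 bond can no longer open to a quinone methide under the strongly basic olefination.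

Step 10
Reactants: 13 3,5-dihydroxybenzyl alcohol
Product: 14 [3,5-bis(methoxymethoxy)phenyl]methanol
Conditions: MOMCl (2.2 equiv), K2CO3, acetone, 0 °C to rt
Reagents that add atoms: chloromethyl methyl ether, COCCl
Why: Phenol-selective Williamson-type O-alkylation, because K2CO3 ionises only the two phenols and the benzylic alcohol stays free.

Step 11
Reactants: 14 [3,5-bis(methoxymethoxy)phenyl]methanol
Product: 15 1-(bromomethyl)-3,5-bis(methoxymethoxy)benzene
Conditions: CBr4, PPh3, CH2Cl2, 0 °C
Reagents that add atoms: tetrabromomethane, BrC(Br)(Br)Br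
Why: Appel bromination converts the benzylic alcohol into the bromide under neutral conditions compatible with the acetals.

Step 12
Reactants: 15 1-(bromomethyl)-3,5-bis(methoxymethoxy)benzene
Product: 16 diethyl {[3,5-bis(methoxymethoxy)phenyl]methyl}phosphonate
Conditions: P(OEt)3, neat, 130 °C
Reagents that add atoms: triethyl phosphite, CCOP(OCC)OCC
Why: Michaelis–Arbuzov reaction of the benzylic bromide with triethyl phosphite gives the phosphonate while the volatile bromoethane distils off.

Step 13
Reactants: 12 (2S,3S)-2-[3,5-bis(methoxymethoxy)phenyl]-3-[3,4-bis(methoxymethoxy)phenyl]-2,3-dihydro-1,4-benzodioxine-7-carbaldehyde + 16 diethyl {[3,5-bis(methoxymethoxy)phenyl]methyl}phosphonate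
Product: 17 (2S,3S)-2-[3,5-bis(methoxymethoxy)phenyl]-3-[3,4-bis(methoxymethoxy)phenyl]-7-{(E)-2-[3,5-bis(methoxymethoxy)phenyl]ethenyl}-2,3-dihydro-1,4-benzodioxine
Conditions: KOtBu, THF, 0 °C to rt
Reagents that add atoms: none
Why: Horner–Wadsworth–Emmons olefination of the non-enolisable aryl aldehyde with the benzylic phosphonate anion should give the E stilbene, and neither stereocentre is touched because C2–H and C3–H are not acidic and all phenols are capped.

Step 14
Reactants: 17 (2S,3S)-2-[3,5-bis(methoxymethoxy)phenyl]-3-[3,4-bis(methoxymethoxy)phenyl]-7-{(E)-2-[3,5-bis(methoxymethoxy)phenyl]ethenyl}-2,3-dihydro-1,4-benzodioxine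
Product: 18 5-{(E)-2-[(2S,3S)-3-(3,4-dihydroxyphenyl)-2-(3,5-dihydroxyphenyl)-2,3-dihydro-1,4-benzodioxin-7-yl]ethenyl}benzene-1,3-diol (CNP0419909.1)
Conditions: HCl (1.25 M in MeOH), THF, 40 °C, argon, dark
Reagents that add atoms: none
Why: Acid-catalysed transacetalisation to methanol cleaves all five aryl methoxymethyl ethers, while C2 has no ionisable path and any reversible ionisation at C3 returns to the trans ring, so the (2S,3S) configuration should be kept.

**Compound list**

1 | 3,4-dihydroxybenzaldehyde | O=Cc1ccc(O)c(O)c1 | starting material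
2 | 4-(allyloxy)-3-hydroxybenzaldehyde | O=Cc1ccc(OCC=C)c(O)c1 | intermediate
3 | 4-(allyloxy)-3-(methoxymethoxy)benzaldehyde | O=Cc1ccc(OCC=C)c(OCOC)c1 | intermediate
4 | 1-(allyloxy)-4-ethynyl-2-(methoxymethoxy)benzene | C#Cc1ccc(OCC=C)c(OCOC)c1 | intermediate
5 | 4-(allyloxy)-3-({(Z)-2-[4-(allyloxy)-3-(methoxymethoxy)phenyl]ethenyl}oxy)benzaldehyde | O=Cc1ccc(OCC=C)c(c1)O/C=C\c1ccc(OCC=C)c(OCOC)c1 | intermediate
6 | 4-hydroxy-3-({(Z)-2-[4-hydroxy-3-(methoxymethoxy)phenyl]ethenyl}oxy)benzaldehyde | O=Cc1ccc(O)c(c1)O/C=C\c1ccc(O)c(OCOC)c1 | intermediate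
7 | phloroglucinol (benzene-1,3,5-triol) | Oc1cc(O)cc(O)c1 | starting material
8 | 3,5-bis(methoxymethoxy)phenol | COCOc1cc(O)cc(OCOC)c1 | intermediate
9 | 3,5-bis(methoxymethoxy)phenyl trifluoromethanesulfonate | COCOc1cc(OCOC)cc(OS(=O)(=O)C(F)(F)F)c1 | intermediate
10 | 3-{(1R)-1-[3,5-bis(methoxymethoxy)phenyl]-2-[3-(methoxymethoxy)-4-oxocyclohexa-2,5-dien-1-ylidene]ethoxy}-4-hydroxybenzaldehyde (p-quinone methide, not isolated; same spatial arrangement at the stereocentre as C2 of 11, exocyclic alkene geometry open) | O=Cc1ccc(O)c(c1)O[C@@H](c1cc(OCOC)cc(OCOC)c1)C=C1C=CC(=O)C(OCOC)=C1 | intermediate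
11 | (2S,3S)-2-[3,5-bis(methoxymethoxy)phenyl]-3-[4-hydroxy-3-(methoxymethoxy)phenyl]-2,3-dihydro-1,4-benzodioxine-7-carbaldehyde | O=Cc1ccc2c(c1)O[C@@H](c1cc(OCOC)cc(OCOC)c1)[C@H](c1ccc(O)c(OCOC)c1)O2 | intermediate
12 | (2S,3S)-2-[3,5-bis(methoxymethoxy)phenyl]-3-[3,4-bis(methoxymethoxy)phenyl]-2,3-dihydro-1,4-benzodioxine-7-carbaldehyde | O=Cc1ccc2c(c1)O[C@@H](c1cc(OCOC)cc(OCOC)c1)[C@H](c1ccc(OCOC)c(OCOC)c1)O2 | intermediate
13 | 3,5-dihydroxybenzyl alcohol | OCc1cc(O)cc(O)c1 | starting material
14 | [3,5-bis(methoxymethoxy)phenyl]methanol | OCc1cc(OCOC)cc(OCOC)c1 | intermediate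
15 | 1-(bromomethyl)-3,5-bis(methoxymethoxy)benzene | BrCc1cc(OCOC)cc(OCOC)c1 | intermediate
16 | diethyl {[3,5-bis(methoxymethoxy)phenyl]methyl}phosphonate | CCOP(=O)(OCC)Cc1cc(OCOC)cc(OCOC)c1 | intermediate
17 | (2S,3S)-2-[3,5-bis(methoxymethoxy)phenyl]-3-[3,4-bis(methoxymethoxy)phenyl]-7-{(E)-2-[3,5-bis(methoxymethoxy)phenyl]ethenyl}-2,3-dihydro-1,4-benzodioxine | COCOc1cc(OCOC)cc(/C=C/c2ccc3c(c2)O[C@@H](c2cc(OCOC)cc(OCOC)c2)[C@H](c2ccc(OCOC)c(OCOC)c2)O3)c1 | intermediate
18 | 5-{(E)-2-[(2S,3S)-3-(3,4-dihydroxyphenyl)-2-(3,5-dihydroxyphenyl)-2,3-dihydro-1,4-benzodioxin-7-yl]ethenyl}benzene-1,3-diol | Oc1cc(O)cc(/C=C/c2ccc3c(c2)O[C@@H](c2cc(O)cc(O)c2)[C@H](c2ccc(O)c(O)c2)O3)c1 | target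

**Step count and risks**

Total step count: 14. Longest linear sequence: 9 steps (1, 2, 3, 4, 5, 8, 9, 13, 14).

Steps most likely to fail:

1. Step 8 (the step labelled as a proposed new method). β-Hydride elimination toward C2 may overtake release of the quinone methide. The aryl group may be transferred to C3 instead of C2. Enantioface discrimination on an acyclic 1,2-disubstituted alkene may be weak, and a phenol may be O-arylated.
 Fallback with known reactions only, setting out from 3 and 16 and coming back at 11. Horner–Wadsworth–Emmons olefination of 3 with 16 (KOtBu, THF) gives 1-(allyloxy)-4-{(E)-2-[3,5-bis(methoxymethoxy)phenyl]ethenyl}-2-(methoxymethoxy)benzene F1. Shi epoxidation (L-fructose-derived enantiomer of the Shi ketone, KHSO5 as Oxone, K2CO3 buffer, MeCN/dimethoxymethane/water, 0 °C) should give (2S,3S)-2-[4-(allyloxy)-3-(methoxymethoxy)phenyl]-3-[3,5-bis(methoxymethoxy)phenyl]oxirane F2, which fixes the future C2 by reagent control. Commercial 3-bromo-4-hydroxybenzaldehyde (O=Cc1ccc(O)c(Br)c1) with Cs2CO3 in DMF at 60 °C should open the epoxide at the carbon that carries the para-alkoxy aryl group, the only one able to support positive charge. The opening should go mainly with inversion and give 3-bromo-4-{(1R,2S)-1-[4-(allyloxy)-3-(methoxymethoxy)phenyl]-2-[3,5-bis(methoxymethoxy)phenyl]-2-hydroxyethoxy}benzaldehyde F3. Intramolecular Ullmann-type etherification of the secondary alcohol with the aryl bromide (CuI, 1,10-phenanthroline, Cs2CO3, toluene, 110 °C) keeps the carbinol configuration and closes the ring to the cis compound (2S,3R)-3-[4-(allyloxy)-3-(methoxymethoxy)phenyl]-2-[3,5-bis(methoxymethoxy)phenyl]-2,3-dihydro-1,4-benzodioxine-7-carbaldehyde F4. Pd(PPh3)4 with K2CO3 in MeOH at 40 °C removes the allyl group to give (2S,3R)-2-[3,5-bis(methoxymethoxy)phenyl]-3-[4-hydroxy-3-(methoxymethoxy)phenyl]-2,3-dihydro-1,4-benzodioxine-7-carbaldehyde F5. Its phenoxide should open reversibly to 10 and reclose to the trans isomer 11; a partly retentive epoxide opening converges on 11 in the same way.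

2. Step 4. Addition of a formyl-deactivated phenoxide to an electron-rich alkyne may be sluggish. Prolonged heating may erode the Z geometry, and the alkyne may add as an acetylide to the aldehyde.
 Fallback setting out from 3 (with 2 as coupling partner) and coming back at 5. Stork–Zhao olefination of 3 ((iodomethyl)triphenylphosphonium iodide, NaN(SiMe3)2, THF/DMPU, −78 °C) should give 1-(allyloxy)-4-[(Z)-2-iodoethenyl]-2-(methoxymethoxy)benzene F6. Ullmann-type O-vinylation of 2 with F6 (CuI, N,N-dimethylglycine, Cs2CO3, 1,4-dioxane, 60 °C) proceeds with retention of alkene geometry and gives 5.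

3. Step 13. Addition of the phosphonate anion to the electron-rich, hindered aldehyde may be slow, and incomplete E selectivity would leave a Z isomer that is hard to remove.
 Fallback setting out from 12 (with 9 as coupling partner) and coming back at 17. Wittig methylenation of 12 (Ph3PCH3Br, KOtBu, THF, 0 °C) gives (2S,3S)-2-[3,5-bis(methoxymethoxy)phenyl]-3-[3,4-bis(methoxymethoxy)phenyl]-7-ethenyl-2,3-dihydro-1,4-benzodioxine F7. Mizoroki–Heck reaction of F7 with triflate 9 (Pd(OAc)2, tri-o-tolylphosphine, LiCl, Et3N, DMF, 90 °C) should give 17. LiCl steers the triflate onto the neutral pathway, so the aryl group goes to the terminal carbon, and syn β-hydride elimination gives the E alkene.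

Further compounds
F1 | step 8 | 1-(allyloxy)-4-{(E)-2-[3,5-bis(methoxymethoxy)phenyl]ethenyl}-2-(methoxymethoxy)benzene | C=CCOc1ccc(/C=C/c2cc(OCOC)cc(OCOC)c2)cc1OCOC
F2 | step 8 | (2S,3S)-2-[4-(allyloxy)-3-(methoxymethoxy)phenyl]-3-[3,5-bis(methoxymethoxy)phenyl]oxirane | C=CCOc1ccc(cc1OCOC)[C@@H]1O[C@H]1c1cc(OCOC)cc(OCOC)c1
F3 | step 8 | 3-bromo-4-{(1R,2S)-1-[4-(allyloxy)-3-(methoxymethoxy)phenyl]-2-[3,5-bis(methoxymethoxy)phenyl]-2-hydroxyethoxy}benzaldehyde | O=Cc1ccc(c(Br)c1)O[C@H](c1ccc(OCC=C)c(OCOC)c1)[C@@H](O)c1cc(OCOC)cc(OCOC)c1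
F4 | step 8 | (2S,3R)-3-[4-(allyloxy)-3-(methoxymethoxy)phenyl]-2-[3,5-bis(methoxymethoxy)phenyl]-2,3-dihydro-1,4-benzodioxine-7-carbaldehyde | O=Cc1ccc2c(c1)O[C@@H](c1cc(OCOC)cc(OCOC)c1)[C@@H](c1ccc(OCC=C)c(OCOC)c1)O2
F5 | step 8 | (2S,3R)-2-[3,5-bis(methoxymethoxy)phenyl]-3-[4-hydroxy-3-(methoxymethoxy)phenyl]-2,3-dihydro-1,4-benzodioxine-7-carbaldehyde | O=Cc1ccc2c(c1)O[C@@H](c1cc(OCOC)cc(OCOC)c1)[C@@H](c1ccc(O)c(OCOC)c1)O2
F6 | step 4 | 1-(allyloxy)-4-[(Z)-2-iodoethenyl]-2-(methoxymethoxy)benzene | I/C=C\c1ccc(OCC=C)c(OCOC)c1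
F7 | step 13 | (2S,3S)-2-[3,5-bis(methoxymethoxy)phenyl]-3-[3,4-bis(methoxymethoxy)phenyl]-7-ethenyl-2,3-dihydro-1,4-benzodioxine | C=Cc1ccc2c(c1)O[C@@H](c1cc(OCOC)cc(OCOC)c1)[C@H](c1ccc(OCOC)c(OCOC)c1)O2
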